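**Retrosynthetic overview**

- Feature: number the ring C1 (tertiary carbinol carbon carrying hexadecyl), C2=C3 (alkene), C4 (ketone carbon), C5 (CH bearing CO2Me). The only ring alkene lies between C1 and C4, so with C4 as a carbinol the cyclopentene is a 1,6-diene in disguise, with one vinyl group on C1 and one on C4.
- Target 15 ⇒ cyclopentene diol 14 (C4 carbinol to ketone with MnO2) ⇒ diene diol 13 (metathesis closure of C2=C3; the single ring, formed in step 7).
- 13 ⇒ C4–C5 aldol disconnection: dianion of β-hydroxy ester 10 plus acrolein.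
- 10 ⇒ dioxolanone 7 (ring carbonyl to vinyl by hydride, then Wittig) ⇒ pivalaldehyde acetal 3 of (S)-malic acid, alkylated with retention by 1-iodohexadecane, which sets C1.

Key step: step 7

Remark (assumption on the chemistry): the aldol of step 6 is taken to give a mixture of epimers at its two new centres; 13 and 14 denote the isomer drawn, and the epimers are carried along because step 8 oxidises the carbinol and lets the ester-bearing carbon equilibrate; changes of CIP descriptor along the route (10 → 13, 14 → 15) reflect priority changes only.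

**Route**

Step 1
Reactants: 1 (S)-malic acid; 2 pivalaldehyde
Product: 3 2-[(2S,4S)-2-tert-butyl-5-oxo-1,3-dioxolan-4-yl]acetic acid
Conditions: 2 (1.5 equiv), TsOH·H2O (cat.), H2SO4 (cat.), pentane, reflux, Dean–Stark; recrystallisation
Reagents that add atoms: none
Why: Acid-catalysed acetalisation of the α-hydroxy acid unit (dioxolanone formation) closes the five-membered acylal in preference to the six-membered alternative through the β-carboxyl, and under equilibrating conditions the new acetal centre settles cis to the side chain (2S) under control of the malic acid centre, the minor trans isomer being removed by crystallisation.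

Step 2
Reactants: 3 2-[(2S,4S)-2-tert-butyl-5-oxo-1,3-dioxolan-4-yl]acetic acid; 4 1-iodohexadecane
Product: 6 2-[(2S,4S)-2-tert-butyl-4-hexadecyl-5-oxo-1,3-dioxolan-4-yl]acetic acid, via dilithio enolate 5 (not isolated)
Conditions: LiN(SiMe3)2 (2.2 equiv), THF, −78 °C; 4 (1.5 equiv), DMPU, −78 → −30 °C; dilute aq HCl, 0 °C
Reagents that add atoms: none
Why: Enolate alkylation under self-regeneration of stereocentres: deprotonation flattens C4 while the acetal centre persists, and the SN2 attack on the primary iodide should occur on the enolate face opposite to the tert-butyl group, so that hexadecyl takes the place of the former hydrogen with overall retention and fixes the future C1 centre.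

Step 3
Reactants: 6 2-[(2S,4S)-2-tert-butyl-4-hexadecyl-5-oxo-1,3-dioxolan-4-yl]acetic acid
Product: 7 methyl 2-[(2S,4S)-2-tert-butyl-4-hexadecyl-5-oxo-1,3-dioxolan-4-yl]acetate
Conditions: MeI (1.5 equiv), KHCO3 (2 equiv), DMF, 23 °C
Reagents that add atoms: iodomethane, CI
Why: O-Alkylation of the potassium carboxylate (SN2 esterification) is mild enough to leave the acylal ring and the now non-enolisable quaternary centre untouched.

Step 4
Reactants: 7 methyl 2-[(2S,4S)-2-tert-butyl-4-hexadecyl-5-oxo-1,3-dioxolan-4-yl]acetate
Product: 8 methyl 2-[(2S,4S,5RS)-2-tert-butyl-4-hexadecyl-5-hydroxy-1,3-dioxolan-4-yl]acetate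
Conditions: iBu2AlH (1.1 equiv), CH2Cl2, −78 °C; MeOH, then aq KNaC4H4O6; used crude
Reagents that add atoms: none
Why: Partial reduction of a lactone to a lactol with iBu2AlH: the α-oxygenated acylal carbonyl is far more electrophilic than the side-chain methyl ester and its tetrahedral aluminium hemiacetal is stable at −78 °C, so a single hydride should be delivered there only, the new hemiacetal centre forming as an inconsequential anomeric mixture.

Step 5
Reactants: 8 methyl 2-[(2S,4S,5RS)-2-tert-butyl-4-hexadecyl-5-hydroxy-1,3-dioxolan-4-yl]acetate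
Product: 10 methyl (3S)-3-ethenyl-3-hydroxynonadecanoate, via hydroxy aldehyde 9 (not isolated)
Conditions: Ph3PCH3Br (4 equiv), n-BuLi (3.8 equiv), THF, 0 °C; add 8 at −78 °C, then 0 °C; aq NH4Cl
Reagents that add atoms: methyltriphenylphosphonium bromide, C[P+](c1ccccc1)(c1ccccc1)c1ccccc1.[Br-]
Why: Wittig methylenation of a lactol: the basic ylide opens the deprotonated hemiacetal to the α-hydroxy aldehyde with release of pivalaldehyde (itself methylenated by the excess ylide), and the non-enolisable aldehyde is converted into the vinyl group without touching the quaternary centre, the cold conditions and lithium counterion disfavouring retro-aldol cleavage of the tertiary alkoxide.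

Step 6
Reactants: 10 methyl (3S)-3-ethenyl-3-hydroxynonadecanoate; 11 acrolein
Product: 13 methyl (2S,3R)-3-ethenyl-3-hydroxy-2-[(1S)-1-hydroxyprop-2-en-1-yl]nonadecanoate, via dilithio dianion 12 (not isolated)
Conditions: LiN(iPr)2 (2.3 equiv), THF, −78 → −30 °C; 11 (1.5 equiv), −78 °C; AcOH/THF quench at −78 °C
Reagents that add atoms: none
Why: Dianion aldol of a β-hydroxy ester (Fráter–Seebach type): the alkoxide protects the β-oxygen from elimination, the chelated lithium enolate adds 1,2 to acrolein at low temperature, and the two new centres (ester-bearing carbon and secondary carbinol) are expected to form with little control, which is tolerated because the carbinol is later oxidised and the ester-bearing carbon later becomes epimerisable.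

Step 7
Reactants: 13 methyl (2S,3R)-3-ethenyl-3-hydroxy-2-[(1S)-1-hydroxyprop-2-en-1-yl]nonadecanoate
Product: 14 methyl (1S,2R,5S)-2-hexadecyl-2,5-dihydroxycyclopent-3-ene-1-carboxylate
Conditions: second-generation Grubbs catalyst (H2IMes)(PCy3)Cl2Ru=CHPh (5 mol %), 1,4-benzoquinone (10 mol %), degassed CH2Cl2 (5 mM), 40 °C
Reagents that add atoms: none
Why: Ring-closing olefin metathesis: the ruthenium benzylidene first exchanges with the less hindered vinyl group beside the secondary carbinol, the resulting alkylidene adds [2+2] across the vinyl group on the quaternary carbinol carbon, and retro-[2+2] of the ruthenacyclobutane releases the cyclopentene and Ru=CH2, so that ethylene is the only by-product. The closest known reaction type is the closure of hepta-1,6-diene-3,5-diols and related dienes with unprotected allylic hydroxyls to cyclopentenols by the same catalyst. The single ring of the target, the five-membered carbocycle, is closed by intramolecular alkylidene–alkene cycloaddition within a 1,6-diene, the two internal vinyl carbons becoming C2=C3. No stereocentre is formed, the three existing centres are not touched and the ring alkene can only be cis. The step needs ring closure to outrun cross-metathesis and isomerisation of the allylic carbinols, which the high dilution, the favourable five-membered ring size, two monosubstituted alkenes and the rate-enhancing allylic hydroxyls should secure, while keeping C4 as a carbinol spares the catalyst an electron-poor enone and an acidic β-keto ester.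

Step 8
Reactants: 14 methyl (1S,2R,5S)-2-hexadecyl-2,5-dihydroxycyclopent-3-ene-1-carboxylate
Product: 15 methyl (1R,2R)-2-hexadecyl-2-hydroxy-5-oxocyclopent-3-ene-1-carboxylate
Conditions: activated MnO2 (20 equiv), CH2Cl2, 23 °C; filtration through Celite; rapid chromatography on neutral SiO2
Reagents that add atoms: none
Why: Allylic oxidation with MnO2 touches only the secondary allylic carbinol (the tertiary one has no carbinol hydrogen) and runs under neutral heterogeneous conditions that should spare the dehydration- and retro-aldol-prone γ-hydroxy enone, while the ester-bearing carbon, now flanked by ketone and ester, equilibrates through the enol so that any epimeric material converges on the isomer with the ester trans to hexadecyl and cis to the hydroxyl.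

**Compound list**

1 | (S)-malic acid | O[C@@H](CC(O)=O)C(O)=O | starting material
2 | pivalaldehyde | CC(C)(C)C=O | starting material
3 | 2-[(2S,4S)-2-tert-butyl-5-oxo-1,3-dioxolan-4-yl]acetic acid | CC(C)(C)[C@H]1O[C@@H](CC(O)=O)C(=O)O1 | intermediate
4 | 1-iodohexadecane | CCCCCCCCCCCCCCCCI | starting material
5 | dilithio enolate-carboxylate of 3 (not isolated) | CC(C)(C)[C@H]1OC(CC(=O)[O-])=C([O-])O1.[Li+].[Li+] | intermediate
6 | 2-[(2S,4S)-2-tert-butyl-4-hexadecyl-5-oxo-1,3-dioxolan-4-yl]acetic acid | CC(C)(C)[C@H]1O[C@@](CCCCCCCCCCCCCCCC)(CC(O)=O)C(=O)O1 | intermediate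
7 | methyl 2-[(2S,4S)-2-tert-butyl-4-hexadecyl-5-oxo-1,3-dioxolan-4-yl]acetate | CC(C)(C)[C@H]1O[C@@](CCCCCCCCCCCCCCCC)(CC(=O)OC)C(=O)O1 | intermediate
8 | methyl 2-[(2S,4S,5RS)-2-tert-butyl-4-hexadecyl-5-hydroxy-1,3-dioxolan-4-yl]acetate (anomeric mixture) | CC(C)(C)[C@H]1O[C@@](CCCCCCCCCCCCCCCC)(CC(=O)OC)C(O)O1 | intermediate
9 | methyl (3S)-3-formyl-3-hydroxynonadecanoate (not isolated) | CCCCCCCCCCCCCCCC[C@](O)(CC(=O)OC)C=O | intermediate
10 | methyl (3S)-3-ethenyl-3-hydroxynonadecanoate | CCCCCCCCCCCCCCCC[C@](O)(CC(=O)OC)C=C | intermediate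
11 | acrolein | C=CC=O | starting material
12 | dilithio alkoxide-enolate of 10 (not isolated) | CCCCCCCCCCCCCCCC[C@]([O-])(C=C(OC)[O-])C=C.[Li+].[Li+] | intermediate
13 | methyl (2S,3R)-3-ethenyl-3-hydroxy-2-[(1S)-1-hydroxyprop-2-en-1-yl]nonadecanoate (isomer drawn; epimers accompany it) | CCCCCCCCCCCCCCCC[C@@](O)(C=C)[C@@H](C(=O)OC)[C@@H](O)C=C | intermediate
14 | methyl (1S,2R,5S)-2-hexadecyl-2,5-dihydroxycyclopent-3-ene-1-carboxylate (isomer drawn; epimers accompany it) | CCCCCCCCCCCCCCCC[C@@]1(O)C=C[C@H](O)[C@@H]1C(=O)OC | intermediate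
15 | methyl (1R,2R)-2-hexadecyl-2-hydroxy-5-oxocyclopent-3-ene-1-carboxylate | CCCCCCCCCCCCCCCC[C@@]1(O)C=CC(=O)[C@@H]1C(=O)OC | target

**Step count**

Total step count: 8. Longest linear sequence: 8 steps, from (S)-malic acid 1 to 15.

**Steps most likely to fail**

1. Step 7 (ring closure). What may go wrong: catalyst decomposition to ruthenium hydride species that isomerise the free secondary allylic carbinol to an ethyl ketone, or slow engagement of the vinyl group on the quaternary carbon so that intermolecular metathesis takes over. The fallback sets out from 13 and returns at 14. The secondary carbinol alone is silylated (Et3SiCl, imidazole, DMF, 0 °C; the tertiary hydroxyl is too hindered to react) to give methyl (2S,3R)-3-ethenyl-3-hydroxy-2-[(1S)-1-(triethylsilyloxy)prop-2-en-1-yl]nonadecanoate F1, which no longer has the free secondary allylic carbinol that the isomerisation needs. Closure with the second-generation Hoveyda–Grubbs catalyst (H2IMes)Cl2Ru=CH(C6H4-2-OiPr) in toluene at 60 °C should give methyl (1S,2R,5S)-2-hexadecyl-2-hydroxy-5-(triethylsilyloxy)cyclopent-3-ene-1-carboxylate F2. Buffered HF·pyridine in THF/pyridine at 0 °C then returns 14.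

2. Step 2 (alkylation). What may go wrong: the dioxolanone enolate decomposes at the temperatures needed for SN2 on an unactivated primary iodide, so conversion stays low. The fallback sets out from 3 and returns at 6. Dianion 5 is generated as in step 2 and quenched at −78 °C with allyl bromide, a reactive electrophile under the same facial control, to give 2-[(2S,4S)-2-tert-butyl-5-oxo-4-(prop-2-en-1-yl)-1,3-dioxolan-4-yl]acetic acid F3. Cross-metathesis with excess 1-pentadecene (second-generation Grubbs catalyst (H2IMes)(PCy3)Cl2Ru=CHPh, CH2Cl2, 40 °C) should give 2-[(2S,4S)-2-tert-butyl-4-(hexadec-2-en-1-yl)-5-oxo-1,3-dioxolan-4-yl]acetic acid F4 as an E/Z mixture. Hydrogenation (H2, Pd/C, EtOAc) returns 6.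

3. Step 4 (lactol formation). What may go wrong: loss of chemoselectivity, with hydride also attacking the side-chain methyl ester or reducing past the lactol stage. The fallback sets out from 6 and returns at 10, so that no second ester is present during the hydride and ylide steps. Acid 6 is first converted in the flask into lithium 2-[(2S,4S)-2-tert-butyl-4-hexadecyl-5-oxo-1,3-dioxolan-4-yl]acetate F5 (LiN(SiMe3)2, 1.0 equiv, THF, −78 °C), whose carboxylate resists hydride. Reduction with iBu2AlH (1.2 equiv, −78 °C) and careful acidification to pH 4 should give 2-[(2S,4S,5RS)-2-tert-butyl-4-hexadecyl-5-hydroxy-1,3-dioxolan-4-yl]acetic acid F6. Excess Ph3P=CH2 (from Ph3PCH3Br and n-BuLi, THF, 0 °C) opens it to (3S)-3-formyl-3-hydroxynonadecanoic acid F7, formed in the flask as its carboxylate, and methylenates this to (3S)-3-ethenyl-3-hydroxynonadecanoic acid F8. Esterification with MeI and KHCO3 in DMF returns 10.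

Further compounds
F1 | step 7 | methyl (2S,3R)-3-ethenyl-3-hydroxy-2-[(1S)-1-(triethylsilyloxy)prop-2-en-1-yl]nonadecanoate | CCCCCCCCCCCCCCCC[C@@](O)(C=C)[C@@H](C(=O)OC)[C@@H](O[Si](CC)(CC)CC)C=C
F2 | step 7 | methyl (1S,2R,5S)-2-hexadecyl-2-hydroxy-5-(triethylsilyloxy)cyclopent-3-ene-1-carboxylate | CCCCCCCCCCCCCCCC[C@@]1(O)C=C[C@H](O[Si](CC)(CC)CC)[C@@H]1C(=O)OC
F3 | step 2 | 2-[(2S,4S)-2-tert-butyl-5-oxo-4-(prop-2-en-1-yl)-1,3-dioxolan-4-yl]acetic acid | CC(C)(C)[C@H]1O[C@@](CC=C)(CC(O)=O)C(=O)O1
F4 | step 2 | 2-[(2S,4S)-2-tert-butyl-4-(hexadec-2-en-1-yl)-5-oxo-1,3-dioxolan-4-yl]acetic acid (E/Z mixture) | CC(C)(C)[C@H]1O[C@@](CC=CCCCCCCCCCCCCC)(CC(O)=O)C(=O)O1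
F5 | step 4 | lithium 2-[(2S,4S)-2-tert-butyl-4-hexadecyl-5-oxo-1,3-dioxolan-4-yl]acetate | CC(C)(C)[C@H]1O[C@@](CCCCCCCCCCCCCCCC)(CC(=O)[O-])C(=O)O1.[Li+]
F6 | step 4 | 2-[(2S,4S,5RS)-2-tert-butyl-4-hexadecyl-5-hydroxy-1,3-dioxolan-4-yl]acetic acid | CC(C)(C)[C@H]1O[C@@](CCCCCCCCCCCCCCCC)(CC(O)=O)C(O)O1
F7 | step 4 | (3S)-3-formyl-3-hydroxynonadecanoic acid | CCCCCCCCCCCCCCCC[C@](O)(CC(O)=O)C=O
F8 | step 4 | (3S)-3-ethenyl-3-hydroxynonadecanoic acid | CCCCCCCCCCCCCCCC[C@](O)(CC(O)=O)C=C
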